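**Plan**

- Retrosynthesis: the three phenols are masked as MOM ethers and an allyl ester is placed on C3. Ring C is then cut at C3–C4 and at O1–C8a together, giving ring A as an ortho-fluoro aroyl ester (8) and ring B with C2, C3 and O1 as an (S)-β-hydroxy ester (14).
- What allows this: in ring C the C4 carbonyl sits ortho to C8a of ring A, so C4/C8a is a 1,3-dielectrophile once C8a carries fluorine (acyl substitution at C4, SNAr at C8a activated by C4=O). O1–C2–C3 is an aldol-type 1,3-O,C pair that becomes an alkoxide–enolate dinucleophile once C3 carries an ester.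
- 8 is cut at C4–C4a and at the bond from C6 to the geranyl CH2 (two successive directed ortho-metalations of 5-fluororesorcinol bis-MOM ether). 14 is cut at C2–C3 (crossed Claisen) and at the C2–H bond (ketone reduction).
- Forward: ring A unit (steps 1–3) and ring B unit (steps 4–6) are made separately; step 7 joins them and closes ring C; step 8 removes the C3 ester; step 9 frees the phenols.
- Stereochemistry: C2 (S) is set by Ru-catalysed asymmetric transfer hydrogenation in step 6 and carried through unchanged. The E alkene comes from geranyl bromide. The single fluorine fixes 6- over 8-geranyl regiochemistry.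

Key step: step 7

Remark: 17 is expected as a mixture of C3 epimers together with its enol; its SMILES leaves C3 undefined, since this centre becomes CH2 in step 8. Geranyl = (2E)-3,7-dimethylocta-2,6-dien-1-yl.

**Step 1**
Reactants: 1 5-fluorobenzene-1,3-diol
Product: 2 1-fluoro-3,5-bis(methoxymethoxy)benzene
Conditions: NaH (2.4 equiv), MOMCl (2.4 equiv), DMF, 0 °C to rt
Reagents that add atoms: chloromethyl methyl ether (MOMCl), COCCl
Why: Williamson-type O-alkylation of both phenoxides gives the acetal groups that protect the phenols and later direct both metalations.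

**Step 2**
Reactants: 2 1-fluoro-3,5-bis(methoxymethoxy)benzene; 3 geranyl bromide
Product: 5 5-fluoro-2-geranyl-1,3-bis(methoxymethoxy)benzene, via aryllithium 4 (not isolated)
Conditions: n-BuLi, TMEDA, THF, −20 °C; then CuBr·SMe2 (10 mol %), 3, −78 °C to rt
Reagents that add atoms: none
Why: Directed ortho-metalation should take place at the carbon flanked by the two OMOM groups (double chelation, no ortho fluorine), and copper-catalysed SN2 allylation of the aryllithium with geranyl bromide should keep the E geometry.

**Step 3**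
Reactants: 5 5-fluoro-2-geranyl-1,3-bis(methoxymethoxy)benzene; 6 allyl chloroformate
Product: 8 allyl 6-fluoro-3-geranyl-2,4-bis(methoxymethoxy)benzoate, via aryllithium 7 (not isolated)
Conditions: s-BuLi, TMEDA, THF, −78 °C; then cannulation into 6 (excess), THF, −78 °C
Reagents that add atoms: none
Why: A second directed ortho-metalation at one of the two equivalent C–H positions flanked by F and OMOM, held at −78 °C so that LiF is not lost, is followed by acylation of the aryllithium with the chloroformate (inverse addition) to give the ester.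

**Step 4**
Reactants: 9 methyl 3-hydroxy-4,5-dimethoxybenzoate
Product: 10 methyl 3,4-dimethoxy-5-(methoxymethoxy)benzoate
Conditions: NaH (1.2 equiv), MOMCl (1.2 equiv), DMF, 0 °C to rt
Reagents that add atoms: chloromethyl methyl ether (MOMCl), COCCl
Why: Williamson-type O-alkylation of the phenoxide installs the same acid-labile group as on ring A, so that one final operation frees all three phenols.

**Step 5**
Reactants: 10 methyl 3,4-dimethoxy-5-(methoxymethoxy)benzoate; 11 allyl acetate
Product: 13 allyl 3-[3,4-dimethoxy-5-(methoxymethoxy)phenyl]-3-oxopropanoate, via lithium enolate 12 (not isolated)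
Conditions: 11 (2.5 equiv), LiN(SiMe3)2 (2.6 equiv), THF, −78 °C; then 10, −78 to 0 °C; AcOH
Reagents that add atoms: none
Why: Crossed Claisen condensation: the preformed lithium enolate of allyl acetate, in excess, acylates the non-enolisable methyl benzoate, and the product is kept as its enolate until the quench.

**Step 6**
Reactants: 13 allyl 3-[3,4-dimethoxy-5-(methoxymethoxy)phenyl]-3-oxopropanoate
Product: 14 allyl (3S)-3-[3,4-dimethoxy-5-(methoxymethoxy)phenyl]-3-hydroxypropanoate
Conditions: RuCl[(S,S)-TsDPEN](p-cymene) (1 mol %), HCO2H/Et3N (5:2), DMF, 30 °C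
Reagents that add atoms: none
Why: Noyori asymmetric transfer hydrogenation of an aryl ketone: the (S,S)-TsDPEN ruthenium hydride should deliver hydrogen to the face that gives the (S)-benzylic alcohol, as with acetophenones (aryl CH/π contact in the six-membered transition state), and it leaves the allyl ester and the MOM ethers untouched.

**Step 7**
Reactants: 14 allyl (3S)-3-[3,4-dimethoxy-5-(methoxymethoxy)phenyl]-3-hydroxypropanoate; 8 allyl 6-fluoro-3-geranyl-2,4-bis(methoxymethoxy)benzoate
Product: 17 allyl (2S)-2-[3,4-dimethoxy-5-(methoxymethoxy)phenyl]-6-geranyl-5,7-bis(methoxymethoxy)-4-oxo-3,4-dihydro-2H-chromene-3-carboxylate, via dilithium dianion 15 (not isolated), via acyclic keto ester 16 (not isolated)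
Conditions: LiN(iPr)2 (2.1 equiv), THF, −78 to −30 °C; 8, −78 to −20 °C; LiN(SiMe3)2 (1.1 equiv), DMPU, −20 to 25 °C; AcOH, −78 °C
Reagents that add atoms: none
Why: Proposed new method: the alkoxide–enolate dianion 15 (a Fráter–Seebach-type dianion) attacks the ester carbonyl of 8 through its enolate carbon, the future C3, in a Claisen condensation that makes C3–C4, and the alkoxide of the resulting 16 (kept as the alkoxide–enolate by the extra LiN(SiMe3)2, a form in which neither retro-aldol cleavage nor loss of water is open) then adds to C8a, the fluorine-bearing carbon ortho to the new C4 acyl group, and expels fluoride from the Meisenheimer-type adduct to make O1–C8a. The closest known reaction types are the Claisen acylation of ester enolates, the alkylation of β-hydroxy ester dianions, and the domino C-acylation/intramolecular SNAr of enolate or enamine 1,3-dinucleophiles with 2-fluorobenzoyl electrophiles that gives chromone-3-carboxylates and 4-quinolones; new here is a chiral alkoxide as the second nucleophile, so that a saturated ring C with its C2 centre already in place results. Ring C closes by 6-exo-trig addition of O1 to C8a (the C8a=C8 π bond of ring A lies outside the new ring) followed by elimination of LiF. No lasting stereocenter is created: C2 is carried over from 14 because neither its C–O nor its C–H bond is touched, and C3 is a transient epimerisable, enolised centre that becomes CH2 in step 8. The step needs C- over O-acylation, which the far more nucleophilic enolate carbon and the unactivated alkyl ester (allyl, so that any ester exchange by the liberated alkoxide is degenerate) should secure, and it needs closure at one defined ortho carbon, which is secured because C8a is the only carbon of ring A that carries fluorine, so no 8-geranyl isomer can arise. The quench is made cold with AcOH so that the product enolate has little chance to open ring C by a retro-oxa-Michael reaction.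

**Step 8**
Reactants: 17 allyl (2S)-2-[3,4-dimethoxy-5-(methoxymethoxy)phenyl]-6-geranyl-5,7-bis(methoxymethoxy)-4-oxo-3,4-dihydro-2H-chromene-3-carboxylate
Product: 18 (2S)-2-[3,4-dimethoxy-5-(methoxymethoxy)phenyl]-6-geranyl-5,7-bis(methoxymethoxy)-2,3-dihydro-4H-chromen-4-one
Conditions: Pd(OAc)2 (5 mol %), PPh3 (20 mol %), HCO2H, Et3N, THF, rt
Reagents that add atoms: none
Why: Tsuji decarboxylation–hydrogenolysis of an allyl β-keto ester: zerovalent palladium formed from Pd(OAc)2 and PPh3 ionises the allyl ester, formate reduces the π-allyl group to propene, and the β-keto acid loses CO2 at room temperature under buffered conditions that should leave C2 and the geranyl alkenes untouched.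

**Step 9**
Reactants: 18 (2S)-2-[3,4-dimethoxy-5-(methoxymethoxy)phenyl]-6-geranyl-5,7-bis(methoxymethoxy)-2,3-dihydro-4H-chromen-4-one
Product: 19 (2S)-5,7-dihydroxy-2-(3-hydroxy-4,5-dimethoxyphenyl)-6-geranyl-2,3-dihydro-4H-chromen-4-one (CNP0228243.1)
Conditions: HCl (3 M aq., 5 equiv), MeOH, 40 °C
Reagents that add atoms: none
Why: Acid-catalysed acetal exchange cleaves the three aryl MOM ethers while methanol traps the formaldehyde unit as dimethoxymethane, and dilute acid at mild temperature is chosen to spare the geranyl chain and the C2 centre.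

**Compound list**

1 | 5-fluorobenzene-1,3-diol | Oc1cc(O)cc(F)c1 | starting material
2 | 1-fluoro-3,5-bis(methoxymethoxy)benzene | COCOc1cc(F)cc(OCOC)c1 | intermediate
3 | geranyl bromide, (2E)-1-bromo-3,7-dimethylocta-2,6-diene | BrC/C=C(\C)CCC=C(C)C | starting material
4 | [4-fluoro-2,6-bis(methoxymethoxy)phenyl]lithium | [Li]c1c(OCOC)cc(F)cc1OCOC | intermediate
5 | 5-fluoro-2-[(2E)-3,7-dimethylocta-2,6-dien-1-yl]-1,3-bis(methoxymethoxy)benzene | COCOc1cc(F)cc(OCOC)c1C/C=C(\C)CCC=C(C)C | intermediate
6 | allyl chloroformate (prop-2-en-1-yl carbonochloridate) | C=CCOC(Cl)=O | starting material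
7 | {6-fluoro-3-[(2E)-3,7-dimethylocta-2,6-dien-1-yl]-2,4-bis(methoxymethoxy)phenyl}lithium | [Li]c1c(F)cc(OCOC)c(C/C=C(\C)CCC=C(C)C)c1OCOC | intermediate
8 | allyl 6-fluoro-3-[(2E)-3,7-dimethylocta-2,6-dien-1-yl]-2,4-bis(methoxymethoxy)benzoate | C=CCOC(=O)c1c(F)cc(OCOC)c(C/C=C(\C)CCC=C(C)C)c1OCOC | intermediate
9 | methyl 3-hydroxy-4,5-dimethoxybenzoate | COC(=O)c1cc(O)c(OC)c(OC)c1 | starting material
10 | methyl 3,4-dimethoxy-5-(methoxymethoxy)benzoate | COC(=O)c1cc(OCOC)c(OC)c(OC)c1 | intermediate
11 | allyl acetate | CC(=O)OCC=C | starting material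
12 | lithium enolate of allyl acetate | [Li+].C=C([O-])OCC=C | intermediate
13 | allyl 3-[3,4-dimethoxy-5-(methoxymethoxy)phenyl]-3-oxopropanoate | C=CCOC(=O)CC(=O)c1cc(OCOC)c(OC)c(OC)c1 | intermediate
14 | allyl (3S)-3-[3,4-dimethoxy-5-(methoxymethoxy)phenyl]-3-hydroxypropanoate | C=CCOC(=O)C[C@H](O)c1cc(OCOC)c(OC)c(OC)c1 | intermediate
15 | dilithium alkoxide–enolate (dianion) of 14 | [Li+].[Li+].C=CCOC([O-])=C[C@H]([O-])c1cc(OCOC)c(OC)c(OC)c1 | intermediate
16 | allyl (3S)-2-[6-fluoro-3-geranyl-2,4-bis(methoxymethoxy)benzoyl]-3-[3,4-dimethoxy-5-(methoxymethoxy)phenyl]-3-hydroxypropanoate (present as its lithium alkoxide–enolate; drawn as the neutral keto form) | C=CCOC(=O)C(C(=O)c1c(F)cc(OCOC)c(C/C=C(\C)CCC=C(C)C)c1OCOC)[C@H](O)c1cc(OCOC)c(OC)c(OC)c1 | intermediate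
17 | allyl (2S)-2-[3,4-dimethoxy-5-(methoxymethoxy)phenyl]-6-[(2E)-3,7-dimethylocta-2,6-dien-1-yl]-5,7-bis(methoxymethoxy)-4-oxo-3,4-dihydro-2H-chromene-3-carboxylate | C=CCOC(=O)C1C(=O)c2c(OCOC)c(C/C=C(\C)CCC=C(C)C)c(OCOC)cc2O[C@@H]1c1cc(OCOC)c(OC)c(OC)c1 | intermediate
18 | (2S)-2-[3,4-dimethoxy-5-(methoxymethoxy)phenyl]-6-[(2E)-3,7-dimethylocta-2,6-dien-1-yl]-5,7-bis(methoxymethoxy)-2,3-dihydro-4H-chromen-4-one | O=C1C[C@@H](c2cc(OCOC)c(OC)c(OC)c2)Oc2cc(OCOC)c(C/C=C(\C)CCC=C(C)C)c(OCOC)c12 | intermediate
19 | (2S)-5,7-dihydroxy-2-(3-hydroxy-4,5-dimethoxyphenyl)-6-[(2E)-3,7-dimethylocta-2,6-dien-1-yl]-2,3-dihydro-4H-chromen-4-one | COc1cc([C@@H]2CC(=O)c3c(cc(O)c(C/C=C(\C)CCC=C(C)C)c3O)O2)cc(O)c1OC | target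

**Step count and risks**

Total step count: 9. Longest linear sequence: 6 steps (steps 1–3 or 4–6, then 7–9).

Steps most likely to fail:

1. Step 7 (proposed new method). O-acylation of the alkoxide could compete and be followed at once by β-elimination to a cinnamate. The SNAr could be slow on the enolised, electron-rich ring, giving time for retro-aldol cleavage or loss of water. The product enolate could open and reclose ring C and erode the C2 configuration. Fallback with known chemistry, setting out from 14 and 5 and returning at 18, so that steps 7 and 8 are replaced: 14 is silylated (TBSCl, imidazole, DMF) to allyl (3S)-3-(tert-butyldimethylsilyloxy)-3-[3,4-dimethoxy-5-(methoxymethoxy)phenyl]propanoate F1. The allyl ester is exchanged for the Weinreb amide (MeNHOMe·HCl, iPrMgCl, THF, −20 °C) to give (3S)-3-(tert-butyldimethylsilyloxy)-3-[3,4-dimethoxy-5-(methoxymethoxy)phenyl]-N-methoxy-N-methylpropanamide F2. Aryllithium 7, made from 5 as in step 3, adds to F2 at −78 °C to give the silyloxy ketone (3S)-3-(tert-butyldimethylsilyloxy)-1-[6-fluoro-3-geranyl-2,4-bis(methoxymethoxy)phenyl]-3-[3,4-dimethoxy-5-(methoxymethoxy)phenyl]propan-1-one F3; this makes C4–C4a instead of C3–C4. Bu4NF (THF, 0 °C to rt) removes the silyl group to give the hydroxy ketone (3S)-1-[6-fluoro-3-geranyl-2,4-bis(methoxymethoxy)phenyl]-3-hydroxy-3-[3,4-dimethoxy-5-(methoxymethoxy)phenyl]propan-1-one F4, whose alkoxide closes ring C by intramolecular SNAr onto the C–F carbon, now activated by a true ortho ketone, to give 18.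

2. Step 2. Deprotonation could occur next to fluorine instead of between the two OMOM groups, followed by loss of LiF to an aryne; the allylation could also go partly SN2′. Fallback from 1, returning at 5: Friedel–Crafts allylation of 1 with geraniol on acidic alumina in 1,2-dichloroethane at reflux, as used for 2-geranyl resorcinols, should give 5-fluoro-2-[(2E)-3,7-dimethylocta-2,6-dien-1-yl]benzene-1,3-diol F5 after separation from the 4-geranyl isomer. Bis-MOM protection (NaH, MOMCl, DMF) then gives 5, so the regiochemistry no longer rests on a metalation.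

3. Step 9. Under protic acid the geranyl alkene nearest the ring could cyclise onto a freed ortho phenol (chroman formation), the freed formaldehyde could condense at C8, and acid-mediated opening of ring C could erode C2. Fallback from 18, returning at 19, with no protic acid: Et3SiOTf and 2,2′-bipyridyl (CH2Cl2, 0 °C) should convert the three aryl MOM ethers directly into silyl ethers, giving (2S)-2-[3,4-dimethoxy-5-(triethylsilyloxy)phenyl]-6-geranyl-5,7-bis(triethylsilyloxy)-2,3-dihydro-4H-chromen-4-one F6. Buffered fluoride (Bu4NF/AcOH 1:1, THF, 0 °C) then frees the phenols to give 19.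

**Further compounds**

F1 | step 7 | allyl (3S)-3-(tert-butyldimethylsilyloxy)-3-[3,4-dimethoxy-5-(methoxymethoxy)phenyl]propanoate | C=CCOC(=O)C[C@H](O[Si](C)(C)C(C)(C)C)c1cc(OCOC)c(OC)c(OC)c1
F2 | step 7 | (3S)-3-(tert-butyldimethylsilyloxy)-3-[3,4-dimethoxy-5-(methoxymethoxy)phenyl]-N-methoxy-N-methylpropanamide | CON(C)C(=O)C[C@H](O[Si](C)(C)C(C)(C)C)c1cc(OCOC)c(OC)c(OC)c1
F3 | step 7 | (3S)-3-(tert-butyldimethylsilyloxy)-1-[6-fluoro-3-geranyl-2,4-bis(methoxymethoxy)phenyl]-3-[3,4-dimethoxy-5-(methoxymethoxy)phenyl]propan-1-one | O=C(C[C@H](O[Si](C)(C)C(C)(C)C)c1cc(OCOC)c(OC)c(OC)c1)c1c(F)cc(OCOC)c(C/C=C(\C)CCC=C(C)C)c1OCOC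
F4 | step 7 | (3S)-1-[6-fluoro-3-geranyl-2,4-bis(methoxymethoxy)phenyl]-3-hydroxy-3-[3,4-dimethoxy-5-(methoxymethoxy)phenyl]propan-1-one | O=C(C[C@H](O)c1cc(OCOC)c(OC)c(OC)c1)c1c(F)cc(OCOC)c(C/C=C(\C)CCC=C(C)C)c1OCOC
F5 | step 2 | 5-fluoro-2-[(2E)-3,7-dimethylocta-2,6-dien-1-yl]benzene-1,3-diol | Oc1cc(F)cc(O)c1C/C=C(\C)CCC=C(C)C
F6 | step 9 | (2S)-2-[3,4-dimethoxy-5-(triethylsilyloxy)phenyl]-6-geranyl-5,7-bis(triethylsilyloxy)-2,3-dihydro-4H-chromen-4-one | O=C1C[C@@H](c2cc(O[Si](CC)(CC)CC)c(OC)c(OC)c2)Oc2cc(O[Si](CC)(CC)CC)c(C/C=C(\C)CCC=C(C)C)c(O[Si](CC)(CC)CC)c12
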